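(The runs are simulated for an exercise; noise was put on by code.)

The flask was closed, stirred and isothermal. I had followed it for some hours as the north-west run. The north-east run differed from it in one charge: cX was 0.030 M against 0.060 M.

| setting | north-west | north-east | flask |
|---|---|---|---|
| L | 0.050 M | 0.050 M | 0.050 M |
| X | 0.060 M | 0.030 M | 0.0600 M |
| Z | 6 mM | 6 mM | 6.0 mM |
| remark | the very flask that is asked about, followed so far | run made earlier |  |
| time |  |  | 8.0 h |

- north-west (time / h: Q / %, G / %): 0.250: 6, 12; 0.417: 7, 17; 0.667: 13, 20; 1.33: 18, 18; 2.00: 21, 13; 3.00: 30, 10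
- north-east (time / h: Q / %, G / %): 0.200: 2, 5; 0.667: 6, 9; 1.00: 8, 9; 2.00: 17, 7; 2.50: 18, 9; 3.00: 21, 6

(readings scatter by 1.5 percentage points)

- a reading or a percentage of G counts all its forms, free or not

* ratio of Q to G at 2.0 min
* ratio of Q to G at 8.0 h

I worked with the fraction of L left, not the fraction made, and counted the Q and G read as what L had become. My measure was the depth: minus the natural log of the fraction of L left, a pseudo-first-order exposure of L. At 0.667 h the depths were 0.400 in the north-west run and 0.163 in the north-east run, a reading of 2.45 between them. At 3.00 h they were 0.511 and 0.315. That late reading of 1.62 lay below the charge ratio of 2.00, so by then the extra X of the north-west run had brought less than in proportion. Yet the L lost by then in the north-west run called for 0.0200 M of X, less than its charge. Both runs held 6 mM of Z, so the charge of Z did not separate them. I suspected that X was going elsewhere, faster in the north-west run.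

The log of the late depth ratio over the log of the charge ratio was 0.699; I called this the charge exponent. It is a reading, with the scatter of its readings. The early reading was higher, so I committed to a rule for late times only, from 3.00 h on: at a fixed time, with L and Z held, depth goes as the charge of X to this power.

The forecast gave 0.37 and 9, saying “The catalyst is evidently dying or being inhibited.”

The flask gave 0.392 and 14.7.

    L + X ⇌ G (K = 15.0 L mol⁻¹, k = 12.0 L mol⁻¹ h⁻¹)
    L + X ⇌ Q (K = 2400 L mol⁻¹, k = 4.60 L mol⁻¹ h⁻¹)
    G + Z ⇌ Q + Z, rate k3*[Z]*[G] forward; the back reaction follows from the equilibrium constant (k = 65.0 L mol⁻¹ h⁻¹)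
    X + G ⇌ D, settled at all times (K = 11.0 L mol⁻¹)
    2 Z → J (k = 12.0 L mol⁻¹ h⁻¹)
    2 X → E (k = 11.0 L mol⁻¹ h⁻¹)

At 8.00 h the flask held L 55.1 %, a depth of 0.597, and X 5.36 % of its charge. Just after the start of this flask, X went by the step to E 5.7 times as fast as by the forward step to Q. At 0.450 h that ratio was still 3.6. For the neighbour flask charged with 0.015 M of X, the exponent gave a depth of 0.227, so 79.7 % of the L charged left at that time; that flask held L at 79.7 %.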